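Ring B is disconnected at the C9–C10 bond. In ring A the C3 oxygen is para to the methyl-bearing quaternary C10, with C4(Me)=C5 between them, so C1–C2–C3–C4–C5–C10 is a latent 3-alkyl-2,4-dimethylphenol. Protonating a diazoketone at C9 lets the para carbon C10 expel N2: one operation closes ring B, creates C10 under the control of C7 and turns the arene into the ring A dienone; the C3 and C8 carbonyls are later reduced from the face opposite the angular methyl. The precursor is an open-chain phenol bearing C6–C7(CH2CO2Me)–C8(=O)–C9H=N2, with C7 set by auxiliary-controlled alkylation and a side-chain methyl ester that is inert to CF3CO2H.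

Key step: step 12

Remark on the chemistry: (2E)-3-methylpent-2-enoic acid, (4R)-4-benzyl-1,3-oxazolidin-2-one, methyl 4-chloro-4-oxobutanoate and (trimethylsilyl)diazomethane are taken as purchasable. Eudesmane numbering is used, β is the face of the C10 methyl group, and C13 is absent ("13-nor") until step 16.

Step 1
Reactants: 1 2,6-dimethylbenzoic acid
Product: 2 2,6-dimethyl-3-nitrobenzoic acid
Conditions: fuming HNO3, conc. H2SO4, 0 °C
Reagents that add atoms: nitric acid, O[N+](=O)[O-]
Why: Electrophilic aromatic nitration, in which both methyl groups (ortho/para) and the carboxyl group (meta) direct to C3 and the first nitro group deactivates the ring against a second one.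

Step 2
Reactants: 2 2,6-dimethyl-3-nitrobenzoic acid
Product: 3 3-amino-2,6-dimethylbenzoic acid
Conditions: H2 (1 atm), 10% Pd/C, MeOH, rt
Reagents that add atoms: none
Why: Catalytic hydrogenation reduces the nitroarene to the aniline and leaves the hindered carboxyl group untouched.

Step 3
Reactants: 3 3-amino-2,6-dimethylbenzoic acid
Product: 5 3-hydroxy-2,6-dimethylbenzoic acid, via arenediazonium hydrogen sulfate 4 (not isolated)
Conditions: NaNO2, 2 M H2SO4, 0–5 °C; then added to 2 M H2SO4 at 90 °C
Reagents that add atoms: water, O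
Why: Diazotisation followed by hydrolytic dediazoniation (phenol synthesis from an arenediazonium salt), with the cold diazonium solution run into hot dilute acid so that its concentration stays low and azo coupling with the phenol is limited.

Step 4
Reactants: 5 3-hydroxy-2,6-dimethylbenzoic acid
Product: 6 3-(hydroxymethyl)-2,4-dimethylphenol
Conditions: LiAlH4, THF, reflux; then 1 M HCl
Reagents that add atoms: none
Why: Hydride reduction of the carboxylic acid to the benzylic alcohol, which proceeds in refluxing THF even at a 2,6-disubstituted benzoic acid, the phenol being carried as its salt and released on acidic work-up.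

Step 5
Reactants: 6 3-(hydroxymethyl)-2,4-dimethylphenol
Product: 8 (2,6-dimethyl-3-{[tri(propan-2-yl)silyl]oxy}phenyl)methanol, via sodium phenoxide 7 (not isolated)
Conditions: NaH (1.0 equiv), THF, 0 °C; then i-Pr3SiCl, 0 °C → rt
Reagents that add atoms: chlorotri(propan-2-yl)silane, CC(C)[Si](Cl)(C(C)C)C(C)C
Why: The phenol, far more acidic than the benzylic alcohol, is converted selectively into its sodium salt and O-silylated (silyl ether formation), while the bulky silyl chloride does not touch the neutral CH2OH group flanked by two ortho methyls.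

Step 6
Reactants: 8 (2,6-dimethyl-3-{[tri(propan-2-yl)silyl]oxy}phenyl)methanol
Product: 9 [3-(bromomethyl)-2,4-dimethylphenoxy]tri(propan-2-yl)silane
Conditions: CBr4, PPh3, CH2Cl2, 0 °C
Reagents that add atoms: tetrabromomethane, BrC(Br)(Br)Br
Why: The Appel reaction converts the primary benzylic alcohol into the bromide under neutral conditions that the aryl silyl ether tolerates.

Step 7
Reactants: 10 (4R)-4-benzyl-1,3-oxazolidin-2-one; 11 methyl 4-chloro-4-oxobutanoate
Product: 12 methyl 4-[(4R)-4-benzyl-2-oxo-1,3-oxazolidin-3-yl]-4-oxobutanoate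
Conditions: Et3N, DMAP (cat.), CH2Cl2, 0 °C → rt
Reagents that add atoms: none
Why: N-Acylation of the oxazolidinone by the acid chloride under nucleophilic catalysis gives the imide, and the methyl ester is inert.

Step 8
Reactants: 12 methyl 4-[(4R)-4-benzyl-2-oxo-1,3-oxazolidin-3-yl]-4-oxobutanoate; 9 [3-(bromomethyl)-2,4-dimethylphenoxy]tri(propan-2-yl)silane
Product: 14 methyl (3R)-4-[(4R)-4-benzyl-2-oxo-1,3-oxazolidin-3-yl]-3-[(2,6-dimethyl-3-{[tri(propan-2-yl)silyl]oxy}phenyl)methyl]-4-oxobutanoate, via sodium Z-enolate 13 (not isolated)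
Conditions: 12 (1.5 equiv), NaN(SiMe3)2 (1.45 equiv), THF, −78 °C; then 9 (1.0 equiv), −78 → −30 °C
Reagents that add atoms: none
Why: Evans asymmetric alkylation, in which the base deprotonates α to the more acidic imide carbonyl to give the chelated Z-enolate and the benzylic bromide enters from the face opposite the benzyl group of the (4R)-auxiliary, which sets C7 as (R).

Step 9
Reactants: 14 methyl (3R)-4-[(4R)-4-benzyl-2-oxo-1,3-oxazolidin-3-yl]-3-[(2,6-dimethyl-3-{[tri(propan-2-yl)silyl]oxy}phenyl)methyl]-4-oxobutanoate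
Product: 16 (2R)-2-[(2,6-dimethyl-3-{[tri(propan-2-yl)silyl]oxy}phenyl)methyl]-4-methoxy-4-oxobutanoic acid, via peroxy acid 15 (not isolated)
Conditions: LiOH, 30% H2O2, THF–H2O (3:1), 0 °C; then aq. Na2SO3; then 1 M HCl
Reagents that add atoms: hydrogen peroxide, OO
Why: Hydroperoxide cleaves the exocyclic imide carbonyl (standard removal of the oxazolidinone auxiliary) much faster than it attacks the unactivated methyl ester or the aryl silyl ether at 0 °C, sulfite reduces the peroxy acid, and C7 is not touched.

Step 10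
Reactants: 16 (2R)-2-[(2,6-dimethyl-3-{[tri(propan-2-yl)silyl]oxy}phenyl)methyl]-4-methoxy-4-oxobutanoic acid; 17 (trimethylsilyl)diazomethane
Product: 19 methyl (3R)-5-diazo-3-[(2,6-dimethyl-3-{[tri(propan-2-yl)silyl]oxy}phenyl)methyl]-4-oxopentanoate, via isobutyl carbonic anhydride 18 (not isolated)
Conditions: i-BuOCOCl, N-methylmorpholine, THF, −15 °C; then 17 (2 M in hexanes), MeCN, 0 °C → rt
Reagents that add atoms: none
Why: The mixed carbonic anhydride acylates the diazoalkane at carbon (first stage of an Arndt–Eistert sequence) and the C-silyl group is lost on work-up, while activation as the anhydride at low temperature avoids ketene formation and keeps C7 intact.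

Step 11
Reactants: 19 methyl (3R)-5-diazo-3-[(2,6-dimethyl-3-{[tri(propan-2-yl)silyl]oxy}phenyl)methyl]-4-oxopentanoate
Product: 20 methyl (3R)-5-diazo-3-[(3-hydroxy-2,6-dimethylphenyl)methyl]-4-oxopentanoate
Conditions: Bu4NF (1.1 equiv), AcOH (1.1 equiv), THF, 0 °C
Reagents that add atoms: none
Why: Fluoride-induced cleavage of the aryl silyl ether, buffered with AcOH so that the medium neither enolises the diazoketone at C7 nor protonates it at C9.

Step 12
Reactants: 20 methyl (3R)-5-diazo-3-[(3-hydroxy-2,6-dimethylphenyl)methyl]-4-oxopentanoate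
Product: 21 methyl (7R,10S)-3,8-dioxo-13-noreudesma-1,4-dien-12-oate (10-methyl and C7 CH2CO2Me cis)
Conditions: CF3CO2H–CH2Cl2 (1:4), −20 °C, slow addition of dilute 20
Reagents that add atoms: none
Why: CF3CO2H protonates the diazo carbon C9 to an α-keto alkanediazonium ion, and the arene carbon C10, para to the C3 hydroxyl, displaces N2 with loss of the phenolic proton, so that ring A becomes the cross-conjugated 1,4-dien-3-one. This is the known acid-promoted aryl-participation cyclisation of phenolic α-diazoketones to fused cyclohexadienones. Ring B closes in a six-membered exo-tet mode through a ring carbon ortho to the tether (fused, not spiro), and the methyl on C10 blocks rearomatisation. The configuration at C10 is controlled by C7: in the chair-like array C5–C6–C7–C8–C9–C10 the CH2CO2Me group sits equatorial, which places the new axial methyl on the same face as the side chain. The step needs attack at C10 and not at C4 (ortho to the hydroxyl), which is secured by the higher nucleophilicity of the para position, by the less crowded C10 (flanked by C1–H, whereas C4 is flanked by the hydroxyl) and by the more stable cross-conjugated product; the methyl ester cannot lose its alkyl group and so does not intercept the diazonium ion. The minor C10 epimer should be removed by chromatography before any basic step, because epimerisation at C7 would turn it into the enantiomer of 21.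

Step 13
Reactants: 21 methyl (7R,10S)-3,8-dioxo-13-noreudesma-1,4-dien-12-oate
Product: 22 methyl (7R,10R)-3,8-dioxo-13-noreudesm-4-en-12-oate
Conditions: H2 (1 atm), RhCl(PPh3)3 (10 mol%), benzene–EtOH (1:1), rt
Reagents that add atoms: none
Why: Homogeneous hydrogenation saturates the disubstituted C1=C2 bond and leaves the tetrasubstituted C4=C5 bond and both carbonyl groups, the known selective 1,2-reduction of cross-conjugated cyclohexadienones.

Step 14
Reactants: 22 methyl (7R,10R)-3,8-dioxo-13-noreudesm-4-en-12-oate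
Product: 24 (7R,8R,10R)-3-oxo-13-noreudesm-4-en-8β,12-olide (cis-fused γ-lactone), via lithium alkoxide 23 (not isolated)
Conditions: LiBH(s-Bu)3 (1.1 equiv), THF, −78 °C; then AcOH, −78 °C → rt
Reagents that add atoms: none
Why: The bulky trialkylborohydride reduces the saturated C8 ketone faster than the hindered conjugated C3 carbonyl and attacks equatorially from the α face, away from the axial C10 methyl, so that the axial 8β-alkoxide forms cis to the C7 side chain and closes the γ-lactone with loss of methoxide (diastereoselective ketone reduction and lactonisation).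

Step 15
Reactants: 24 (7R,8R,10R)-3-oxo-13-noreudesm-4-en-8β,12-olide
Product: 25 (3S,7R,8R,10R)-3β-hydroxy-13-noreudesm-4-en-8β,12-olide
Conditions: NaBH4, CeCl3·7H2O, MeOH, −20 °C
Reagents that add atoms: none
Why: Luche reduction gives clean 1,2-reduction of the enone, with hydride adding axially from the α face of the ring A half-chair, opposite the angular methyl, to give the pseudo-equatorial 3β-alcohol, and the lactone is not reduced.

Step 16
Reactants: 25 (3S,7R,8R,10R)-3β-hydroxy-13-noreudesm-4-en-8β,12-olide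
Product: 28 (3S,7R,8R,10R)-3β-hydroxyeudesma-4,11(13)-dien-8β,12-olide, via Mannich base 26 (not isolated), via trimethylammonium iodide 27 (not isolated)
Conditions: LiN(i-Pr)2 (2.3 equiv), THF, −78 °C; CH2=NMe2+ I− (2.5 equiv), −78 °C → rt; H2O; then MeI, MeOH, rt; then aq. NaHCO3, EtOAc, rt
Reagents that add atoms: N,N-dimethylmethyleneiminium iodide, C=[N+](C)C.[I-]
Why: Mannich-type α-methylenation of a lactone, in which the dianion (3-alkoxide and lactone enolate) is aminomethylated at C11 and quaternisation followed by mild base-induced loss of trimethylamine gives the exocyclic C11=C13 bond, which removes the C11 stereocentre, while any N,O-acetal formed at O3 is hydrolysed on work-up.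

Step 17
Reactants: 28 (3S,7R,8R,10R)-3β-hydroxyeudesma-4,11(13)-dien-8β,12-olide; 29 (2E)-3-methylpent-2-enoic acid
Product: 30 (3S,7R,8R,10R)-3β-[(2E)-3-methylpent-2-enoyloxy]eudesma-4,11(13)-dien-8β,12-olide
Conditions: DCC, DMAP (cat.), CH2Cl2, 0 °C → rt
Reagents that add atoms: none
Why: Steglich esterification acylates the only free hydroxyl (3β, equatorial and allylic) with retention at C3 and without a base strong enough to deconjugate or isomerise the E-enoate.

Step 18
Reactants: 30 (3S,7R,8R,10R)-3β-[(2E)-3-methylpent-2-enoyloxy]eudesma-4,11(13)-dien-8β,12-olide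
Product: 33 methyl (3S,7R,8R,10R)-8β-acetoxy-3β-[(2E)-3-methylpent-2-enoyloxy]eudesma-4,11(13)-dien-12-oate (CNP0118541.1), via lithium carboxylate 31 (not isolated), via hydroxy methyl ester 32 (not isolated)
Conditions: LiOH·H2O (1.05 equiv), THF–H2O (4:1), 0 °C; evaporation; MeI, DMF, 0 °C → rt; MeI removed in vacuo; Ac2O, pyridine, DMAP (cat.), rt
Reagents that add atoms: lithium hydroxide, [Li+].[OH-]; iodomethane, CI; acetic anhydride, CC(=O)OC(C)=O
Why: One equivalent of hydroxide saponifies the strained γ-lactone far faster than the conjugated, β,β-disubstituted O3 ester of a secondary alcohol, the carboxylate is O-methylated under neutral conditions and the 8β-hydroxyl is acetylated at once under DMAP catalysis before it can re-close, with C8 untouched throughout (lactone saponification, carboxylate alkylation, acylation); any lactone that re-forms is 30 and can be resubmitted.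

Compound list
1 | 2,6-dimethylbenzoic acid | Cc1cccc(C)c1C(=O)O | starting material
2 | 2,6-dimethyl-3-nitrobenzoic acid | Cc1ccc([N+](=O)[O-])c(C)c1C(=O)O | intermediate
3 | 3-amino-2,6-dimethylbenzoic acid | Cc1ccc(N)c(C)c1C(=O)O | intermediate
4 | 3-carboxy-2,4-dimethylbenzenediazonium hydrogen sulfate | Cc1ccc([N+]#N)c(C)c1C(=O)O.OS(=O)(=O)[O-] | intermediate
5 | 3-hydroxy-2,6-dimethylbenzoic acid | Cc1ccc(O)c(C)c1C(=O)O | intermediate
6 | 3-(hydroxymethyl)-2,4-dimethylphenol | Cc1ccc(O)c(C)c1CO | intermediate
7 | sodium 3-(hydroxymethyl)-2,4-dimethylphenoxide | Cc1ccc([O-])c(C)c1CO.[Na+] | intermediate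
8 | (2,6-dimethyl-3-{[tri(propan-2-yl)silyl]oxy}phenyl)methanol | Cc1ccc(O[Si](C(C)C)(C(C)C)C(C)C)c(C)c1CO | intermediate
9 | [3-(bromomethyl)-2,4-dimethylphenoxy]tri(propan-2-yl)silane | Cc1ccc(O[Si](C(C)C)(C(C)C)C(C)C)c(C)c1CBr | intermediate
10 | (4R)-4-benzyl-1,3-oxazolidin-2-one | O=C1N[C@H](Cc2ccccc2)CO1 | starting material
11 | methyl 4-chloro-4-oxobutanoate | COC(=O)CCC(Cl)=O | starting material
12 | methyl 4-[(4R)-4-benzyl-2-oxo-1,3-oxazolidin-3-yl]-4-oxobutanoate | COC(=O)CCC(=O)N1[C@H](Cc2ccccc2)COC1=O | intermediate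
13 | sodium Z-enolate of 12 (enolate carbon α to the imide carbonyl) | COC(=O)C/C=C(\[O-])N1[C@H](Cc2ccccc2)COC1=O.[Na+] | intermediate
14 | methyl (3R)-4-[(4R)-4-benzyl-2-oxo-1,3-oxazolidin-3-yl]-3-[(2,6-dimethyl-3-{[tri(propan-2-yl)silyl]oxy}phenyl)methyl]-4-oxobutanoate | Cc1ccc(O[Si](C(C)C)(C(C)C)C(C)C)c(C)c1C[C@H](CC(=O)OC)C(=O)N1[C@H](Cc2ccccc2)COC1=O | intermediate
15 | (2R)-2-[(2,6-dimethyl-3-{[tri(propan-2-yl)silyl]oxy}phenyl)methyl]-4-methoxy-4-oxobutaneperoxoic acid | Cc1ccc(O[Si](C(C)C)(C(C)C)C(C)C)c(C)c1C[C@H](CC(=O)OC)C(=O)OO | intermediate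
16 | (2R)-2-[(2,6-dimethyl-3-{[tri(propan-2-yl)silyl]oxy}phenyl)methyl]-4-methoxy-4-oxobutanoic acid | Cc1ccc(O[Si](C(C)C)(C(C)C)C(C)C)c(C)c1C[C@H](CC(=O)OC)C(=O)O | intermediate
17 | (trimethylsilyl)diazomethane | C[Si](C)(C)C=[N+]=[N-] | starting material
18 | mixed anhydride of 16 and isobutyl hydrogen carbonate | Cc1ccc(O[Si](C(C)C)(C(C)C)C(C)C)c(C)c1C[C@H](CC(=O)OC)C(=O)OC(=O)OCC(C)C | intermediate
19 | methyl (3R)-5-diazo-3-[(2,6-dimethyl-3-{[tri(propan-2-yl)silyl]oxy}phenyl)methyl]-4-oxopentanoate | Cc1ccc(O[Si](C(C)C)(C(C)C)C(C)C)c(C)c1C[C@H](CC(=O)OC)C(=O)C=[N+]=[N-] | intermediate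
20 | methyl (3R)-5-diazo-3-[(3-hydroxy-2,6-dimethylphenyl)methyl]-4-oxopentanoate (precursor of the key step) | Cc1ccc(O)c(C)c1C[C@H](CC(=O)OC)C(=O)C=[N+]=[N-] | intermediate
21 | methyl (7R,10S)-3,8-dioxo-13-noreudesma-1,4-dien-12-oate (product of the key step) | COC(=O)C[C@H]1CC2=C(C)C(=O)C=C[C@]2(C)CC1=O | intermediate
22 | methyl (7R,10R)-3,8-dioxo-13-noreudesm-4-en-12-oate | COC(=O)C[C@H]1CC2=C(C)C(=O)CC[C@]2(C)CC1=O | intermediate
23 | lithium 8β-alkoxide of methyl (7R,8R,10R)-8-hydroxy-3-oxo-13-noreudesm-4-en-12-oate | COC(=O)C[C@H]1CC2=C(C)C(=O)CC[C@]2(C)C[C@H]1[O-].[Li+] | intermediate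
24 | (7R,8R,10R)-3-oxo-13-noreudesm-4-en-8β,12-olide | O=C1C[C@H]2CC3=C(C)C(=O)CC[C@]3(C)C[C@H]2O1 | intermediate
25 | (3S,7R,8R,10R)-3β-hydroxy-13-noreudesm-4-en-8β,12-olide | O=C1C[C@H]2CC3=C(C)[C@@H](O)CC[C@]3(C)C[C@H]2O1 | intermediate
26 | 13-(dimethylamino)-3β-hydroxyeudesm-4-en-8β,12-olide (C11 epimers) | O=C1C(CN(C)C)[C@H]2CC3=C(C)[C@@H](O)CC[C@]3(C)C[C@H]2O1 | intermediate
27 | 13-(trimethylammonio)-3β-hydroxyeudesm-4-en-8β,12-olide iodide (C11 epimers) | O=C1C(C[N+](C)(C)C)[C@H]2CC3=C(C)[C@@H](O)CC[C@]3(C)C[C@H]2O1.[I-] | intermediate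
28 | (3S,7R,8R,10R)-3β-hydroxyeudesma-4,11(13)-dien-8β,12-olide | O=C1C(=C)[C@H]2CC3=C(C)[C@@H](O)CC[C@]3(C)C[C@H]2O1 | intermediate
29 | (2E)-3-methylpent-2-enoic acid | CC/C(C)=C/C(=O)O | starting material
30 | (3S,7R,8R,10R)-3β-[(2E)-3-methylpent-2-enoyloxy]eudesma-4,11(13)-dien-8β,12-olide | O=C1C(=C)[C@H]2CC3=C(C)[C@@H](OC(=O)/C=C(\C)CC)CC[C@]3(C)C[C@H]2O1 | intermediate
31 | lithium 8β-hydroxy-3β-[(2E)-3-methylpent-2-enoyloxy]eudesma-4,11(13)-dien-12-oate | C=C(C(=O)[O-])[C@H]1CC2=C(C)[C@@H](OC(=O)/C=C(\C)CC)CC[C@]2(C)C[C@H]1O.[Li+] | intermediate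
32 | methyl 8β-hydroxy-3β-[(2E)-3-methylpent-2-enoyloxy]eudesma-4,11(13)-dien-12-oate | C=C(C(=O)OC)[C@H]1CC2=C(C)[C@@H](OC(=O)/C=C(\C)CC)CC[C@]2(C)C[C@H]1O | intermediate
33 | methyl (3S,7R,8R,10R)-8β-acetoxy-3β-[(2E)-3-methylpent-2-enoyloxy]eudesma-4,11(13)-dien-12-oate (CNP0118541.1) | C=C(C(=O)OC)[C@H]1CC2=C(C)[C@@H](OC(=O)/C=C(\C)CC)CC[C@]2(C)C[C@H]1OC(C)=O | target

Total step count: 18. Longest linear sequence: 17 steps (steps 1–6 and 8–18); step 7 is a one-step side branch that supplies imide 12.

Steps most likely to fail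

1. Step 12. The alkanediazonium ion may be captured by trifluoroacetate before the arene reacts, attack at C4 may compete, and the methyl group may form on either face of C10 with only moderate preference, since the equatorial bias of the C7 substituent is small in a ring with two sp2 centres. Fallback: setting out from 20, aqueous HBr in Et2O at 0 °C should convert the diazoketone into methyl (3R)-5-bromo-3-[(3-hydroxy-2,6-dimethylphenyl)methyl]-4-oxopentanoate F1 (hydrohalogenation of an α-diazoketone). One equivalent of KOt-Bu in t-BuOH–THF at high dilution then forms the phenoxide, whose para carbon C10 alkylates intramolecularly (phenoxide para-C-alkylation to a cyclohexadienone, the anionic counterpart of aryl participation), and the sequence comes back to the route at 21. No external nucleophile competes in this mode, O-alkylation would need an eight-membered ring, and limiting the base to one equivalent keeps C7 from epimerising.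

2. Step 18. Hydroxide may also cleave or add to the O3 enoate, and the freed 8β-hydroxy ester may re-close to the lactone in competition with acetylation of the hindered axial hydroxyl. Fallback: setting out from 28, silylation (t-BuMe2SiCl, imidazole, DMF) gives 3β-(tert-butyldimethylsilyloxy)eudesma-4,11(13)-dien-8β,12-olide F2, in which no second ester is present. LiOH then gives lithium 8β-hydroxy-3β-(tert-butyldimethylsilyloxy)eudesma-4,11(13)-dien-12-oate F3, MeI in DMF gives methyl 8β-hydroxy-3β-(tert-butyldimethylsilyloxy)eudesma-4,11(13)-dien-12-oate F4, and Ac2O–pyridine–DMAP gives methyl 8β-acetoxy-3β-(tert-butyldimethylsilyloxy)eudesma-4,11(13)-dien-12-oate F5. Excess hydroxide can be used here, and re-closed lactone is simply F2 and is recycled. Bu4NF–AcOH then releases methyl 8β-acetoxy-3β-hydroxyeudesma-4,11(13)-dien-12-oate F6, and Steglich esterification with 29 puts on the enoate last and comes back to the route at 33.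

3. Step 14. Chemoselectivity may be lost, with hydride also adding to the conjugated C3 carbonyl and giving mixtures of partly and fully reduced material.

Further compounds
F1 | step 12 | methyl (3R)-5-bromo-3-[(3-hydroxy-2,6-dimethylphenyl)methyl]-4-oxopentanoate | Cc1ccc(O)c(C)c1C[C@H](CC(=O)OC)C(=O)CBr
F2 | step 18 | 3β-(tert-butyldimethylsilyloxy)eudesma-4,11(13)-dien-8β,12-olide | O=C1C(=C)[C@H]2CC3=C(C)[C@@H](O[Si](C)(C)C(C)(C)C)CC[C@]3(C)C[C@H]2O1
F3 | step 18 | lithium 8β-hydroxy-3β-(tert-butyldimethylsilyloxy)eudesma-4,11(13)-dien-12-oate | C=C(C(=O)[O-])[C@H]1CC2=C(C)[C@@H](O[Si](C)(C)C(C)(C)C)CC[C@]2(C)C[C@H]1O.[Li+]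
F4 | step 18 | methyl 8β-hydroxy-3β-(tert-butyldimethylsilyloxy)eudesma-4,11(13)-dien-12-oate | C=C(C(=O)OC)[C@H]1CC2=C(C)[C@@H](O[Si](C)(C)C(C)(C)C)CC[C@]2(C)C[C@H]1O
F5 | step 18 | methyl 8β-acetoxy-3β-(tert-butyldimethylsilyloxy)eudesma-4,11(13)-dien-12-oate | C=C(C(=O)OC)[C@H]1CC2=C(C)[C@@H](O[Si](C)(C)C(C)(C)C)CC[C@]2(C)C[C@H]1OC(C)=O
F6 | step 18 | methyl 8β-acetoxy-3β-hydroxyeudesma-4,11(13)-dien-12-oate | C=C(C(=O)OC)[C@H]1CC2=C(C)[C@@H](O)CC[C@]2(C)C[C@H]1OC(C)=O
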